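Compound numbers are those of the list that follows the steps.

## Analysis of the target

Marchantin H (18) is a macrocyclic bis(bibenzyl). Four benzene rings are tied into one 18-membered ring by two diaryl ether oxygens (ring A–O–ring B and ring C–O–ring D) and two CH2CH2 bridges (ring B–ring C and ring D–ring A). Ring A is a monophenol with OH on C1, the ether oxygen on C6 and the bridge carbon on C4; ring B is a para-phenylene. Ring C carries the B–C bridge on C1, the ether oxygen on C2 and free hydroxyls on C3 and C4; ring D is a meta-phenylene. There is no stereocentre and no double bond of fixed geometry, so only connectivity has to be controlled; the conformers of the macrocycle are taken to interconvert freely. The two adjacent hydroxyls of ring C are prone to air oxidation and must stay masked to the end, and the ether oxygen on C2 of ring C sits between two ortho substituents, which makes the C–O–D link the most crowded bond to forge. The real difficulty is closing an 18-membered ring at an aryl–oxygen or aryl–carbon bond, which normally means a high-dilution cyclisation of a long open chain, while telling three phenolic oxygens apart. The strategy rests on ring A: the bridge carbon C4 is para to the oxygen on C1, and a ring drawn through O1 has the same size (18) as the ring drawn through C4. The C4–CH2 bond can therefore be traced to an arylacetyl group that first sits on O1 as an ester and is then moved from oxygen to carbon.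

## Retrosynthetic reasoning

18 ⇒ 17. The last disconnection is a functional-group one: the two O–H bonds on C3 and C4 of ring C are traced to the methyl ethers of 17. These hydroxyls are the only oxidation-prone part of 18, so they stay capped until the end, while the ring A hydroxyl, which the key step itself liberates, is left free. The forward step must cleave two aryl methyl ethers and leave two diaryl ethers alone; a boron Lewis acid does this because a diaryl ether has no alkyl carbon to give up.

17 ⇒ 16. The benzylic CH2 attached to C4 of ring A is taken back to a carbonyl group. This turns the D–A bridge into an aryl ketone, the product of an aromatic acylation, and so opens the next cut. Forward, a ketone conjugated to a para-hydroxyphenyl ring has to be reduced to CH2 beside aryl ethers; ionic hydrogenation suits a carbonyl that gives so well stabilised a benzylic cation.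

16 ⇒ 15. The bond cut is C4(ring A)–C(=O). The acyl carbon is not set free but reattached to the oxygen on C1 of the same ring, which gives lactone 15. The cut is made here, and not at an ether or a CH2–CH2 bond, because this is the one bond of the macrocycle whose two ends can be held together beforehand by a second, easily made bond. The gain is that the C–C macrocyclisation becomes an isomerisation of a ring that is already closed. The forward reaction, a Lewis-acid-induced oxygen-to-carbon acyl shift, must deliver the acyl group para to O1 and to no other arene position in the molecule.

15 ⇒ 13. The ester C(=O)–O bond is cut to give hydroxy acid 13; forward, the acid is activated as mixed anhydride 14 and closes onto the ring A hydroxyl. An aryl ester is among the easier bonds to close in a large ring, and the four rigid arenes of 13 limit its conformational freedom. The forward step needs high dilution and an acyl-transfer catalyst, since the nucleophile is a phenolic oxygen.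

13 ⇒ 12 ⇒ 10 ⇒ 5 + 8. Acid 13 comes from methyl ester 12. In 12 the CH2–CH2 bridge between rings B and C is cut between its two carbons by way of stilbene 10, whose C=C bond is the retron of a Wittig reaction between phosphonium salt 5 (through ylide 9) and aldehyde 8. It is the only bridge left, and the cut divides the chain into two diaryl ether halves of similar size. The ring A oxygen that will later carry the acyl group is a benzyl ether in 10, so one hydrogenation saturates the alkene and, through 11, frees the hydroxyl of 12. The carboxyl is a methyl ester, which survives both the Wittig base and the hydrogenation.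

8 ⇒ 6 + 7. The C–O–D ether is cut on the ring C side, at the C2–O bond. The formyl group of 6, the future benzylic carbon of the B–C bridge, stands ortho to the bromine and activates that carbon–halogen bond for a copper-catalysed etherification with 7. The opposite polarity would ask a phenol flanked by two ortho substituents to attack an unactivated ring D halide. The forward coupling must tolerate an aldehyde and an enolisable ester, which decides for a carbonate base in a solvent of low polarity.

5 ⇒ 4 ⇒ 3 ⇒ 1 + 2. Phosphonium salt 5 is derived from alcohol 4 and this from aldehyde 3. In 3 the A–O–B ether is cut on the ring B side, because the para-formyl group of 2 makes its fluoride displaceable by the phenoxide of 1 without any metal. Ring A enters as 1 with no carbon substituent at all and its second oxygen masked as a benzyl ether; the carbon that ends up on C4 arrives only in the key step.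

## Alternatives that were turned down

Alternative 1: The cut is the O–C(ring D) bond of the crowded C–O–D ether, and ring D is not bought as an arene but grown from a six-membered vinylogous acid chloride. Forward, the phenoxide on C2 of ring C of the open-chain chloroenone A2 adds to the chlorine-bearing β-carbon of its tethered cyclohexenone and expels chloride. This closes the 18-membered ring as the macrocyclic 3-aryloxycyclohexenone A1, racemic at the ring carbon that carries the side chain, a centre that vanishes on aromatisation. In its favour, the addition–elimination has one electrophilic carbon only and runs under mild base even with a phenoxide flanked by two ortho substituents. It thus avoids the copper coupling at the most hindered oxygen and any question of regiochemistry, and on that point it is stronger than the chosen route, whose ring closure must select one arene carbon among several. Against it, A1 still carries a carbonyl oxygen that ring D does not have, so reduction, dehydration and dehydrogenation must follow before ring D is aromatic. The chloroenone ring of A2 also has to be built from acyclic carbon at the end of a chain that already contains both CH2CH2 bridges. The chosen strategy offers in exchange four rings that are all purchased as arenes, a ring closure that at the same time forges a skeletal C–C bond of the D–A bridge, and two steps from ring closure to target.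

Alternative 2: The cut is the C(ring A)–O bond of the A–O–B ether, closed oxidatively in the manner assumed for the biosynthesis. Forward, Tl(NO3)3 (trivalent thallium) oxidises the 2,6-dibromophenol of ring A in the open-chain bis(dihalophenol) A4. The oxygen of the 2,6-dichlorophenol of ring B then adds to a bromine-bearing ortho carbon, and zinc reduction of the dienone removes that bromine and gives the macrocyclic bromo dichloro diaryl ether A3. In its favour, the ring closes at room temperature through a C–O bond whose position is fixed by the halogen pattern, and no carbon electrophile is ever exposed to the electron-rich ring C; in regiochemical certainty it is at least as good as the chosen route. Against it, four halogens must be installed and three removed afterwards, and the aryl bromides must survive the hydrogenation of two stilbene bridges that have to be built before the key step. The trioxygenated ring C is itself within reach of a two-electron oxidant, and a stoichiometric thallium salt is a heavy burden. The chosen strategy uses unadorned rings, one Wittig–hydrogenation instead of two and no heavy-metal oxidant. What it gives up is the built-in regiocontrol, which it replaces by the directing power of the ring A phenoxide.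

Alternative 3: The cut is the O–C(ring B) bond of the A–O–B ether, traced to the 19-membered aryl benzoate A6, in which the ring A oxygen is acylated by a ring B carboxyl. Forward, Ni(cod)2 (zerovalent nickel) with 3,4-bis(dicyclohexylphosphino)thiophene would insert into the acyl C–O bond of A6, decarbonylate and reductively eliminate the diaryl ether, contracting the ring by one atom to tri-O-methylmarchantin H A5. In its favour, it shares the idea of converting an easily made macrolactone into the real macrocycle, the new bond can only form at the carbon that carried the carbonyl, and A5 is one deprotection from the target. On regiochemistry and on closeness of the key product to the target it is stronger. Against it, insertion into an ester C(acyl)–O bond, decarbonylation and above all C–O reductive elimination from nickel are favourable when the acyl arene is electron-poor and can chelate the metal, as in azinecarboxylates. Ring B is an electron-neutral para-alkylbenzoate with neither feature, high temperature is needed, and the carbonyl carbon is discarded. Both CH2CH2 bridges must also be made separately beforehand. The chosen strategy keeps the acyl carbon as a skeletal atom of the D–A bridge, runs at room temperature with a commodity Lewis acid, and rests on an acyl transfer whose open-chain version is standard for exactly this ester type.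

Key step: step 9

Assumption: 2-bromo-3,4-dimethoxybenzaldehyde (6) and methyl 2-(3-hydroxyphenyl)acetate (7) are treated as catalogue compounds.

## Route

Step 1
Reactants: 1 2-(benzyloxy)phenol; 2 4-fluorobenzaldehyde
Product: 3 4-[2-(benzyloxy)phenoxy]benzaldehyde
Conditions: K2CO3, DMF, 120 °C
Reagents that add atoms: none
Why: Nucleophilic aromatic substitution by addition–elimination: the para-formyl group stabilises the Meisenheimer adduct and fluoride is the best leaving group for this mechanism. The benzyl ether leaves ring A with a single phenoxide oxygen, so double arylation cannot occur.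

Step 2
Reactants: 3 4-[2-(benzyloxy)phenoxy]benzaldehyde
Product: 4 {4-[2-(benzyloxy)phenoxy]phenyl}methanol
Conditions: NaBH4, MeOH–THF, 0 °C
Reagents that add atoms: none
Why: Borohydride reduction of an aryl aldehyde to the benzylic alcohol; no other group in 3 is reducible under these conditions.

Step 3
Reactants: 4 {4-[2-(benzyloxy)phenoxy]phenyl}methanol
Product: 5 {4-[2-(benzyloxy)phenoxy]benzyl}triphenylphosphonium bromide
Conditions: PPh3·HBr, MeCN, reflux
Reagents that add atoms: triphenylphosphine hydrobromide, Br.c1ccc(cc1)P(c1ccccc1)c1ccccc1
Why: Direct conversion of a benzylic alcohol into its phosphonium salt: protonation and loss of water give a benzylic cation stabilised by the para aryloxy group, which PPh3 captures. The aryl benzyl ether should tolerate this weakly acidic salt.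

Step 4
Reactants: 6 2-bromo-3,4-dimethoxybenzaldehyde; 7 methyl 2-(3-hydroxyphenyl)acetate
Product: 8 methyl 2-[3-(6-formyl-2,3-dimethoxyphenoxy)phenyl]acetate
Conditions: CuI (10 mol %), N,N-dimethylglycine·HCl (30 mol %), Cs2CO3, 1,4-dioxane, 90 °C
Reagents that add atoms: none
Why: Ullmann diaryl ether synthesis; the ortho formyl group activates the C–Br bond toward the copper catalyst. The barely soluble carbonate in dioxane is basic enough for the phenol but should leave the aldehyde and the enolisable ester alone.

Step 5
Reactants: 5 {4-[2-(benzyloxy)phenoxy]benzyl}triphenylphosphonium bromide; 8 methyl 2-[3-(6-formyl-2,3-dimethoxyphenoxy)phenyl]acetate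
Product: 10 methyl 2-{3-[6-(2-{4-[2-(benzyloxy)phenoxy]phenyl}ethenyl)-2,3-dimethoxyphenoxy]phenyl}acetate (E/Z mixture), via phosphorus ylide 9 (not isolated)
Conditions: K2CO3, 18-crown-6 (cat.), CH2Cl2, reflux
Reagents that add atoms: none
Why: Wittig olefination with a semi-stabilised benzylic ylide generated under solid–liquid phase-transfer conditions, which are mild enough for the methyl arylacetate. The alkene geometry is irrelevant because the double bond is hydrogenated next.

Step 6
Reactants: 10 methyl 2-{3-[6-(2-{4-[2-(benzyloxy)phenoxy]phenyl}ethenyl)-2,3-dimethoxyphenoxy]phenyl}acetate (E/Z mixture)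
Product: 12 methyl 2-[3-(6-{2-[4-(2-hydroxyphenoxy)phenyl]ethyl}-2,3-dimethoxyphenoxy)phenyl]acetate, via saturated benzyl ether 11 (not isolated)
Conditions: H2 (1 atm), 10% Pd/C, EtOAc–MeOH, rt
Reagents that add atoms: none
Why: Catalytic hydrogenation saturates the stilbene, and hydrogenolysis of the aryl benzyl ether then frees the ring A hydroxyl in the same flask. Methyl ethers, diaryl ethers and the ester are inert.

Step 7
Reactants: 12 methyl 2-[3-(6-{2-[4-(2-hydroxyphenoxy)phenyl]ethyl}-2,3-dimethoxyphenoxy)phenyl]acetate
Product: 13 2-[3-(6-{2-[4-(2-hydroxyphenoxy)phenyl]ethyl}-2,3-dimethoxyphenoxy)phenyl]acetic acid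
Conditions: LiOH·H2O, THF–H2O, rt; then 1 M HCl
Reagents that add atoms: lithium hydroxide, [Li+].[OH-]
Why: Saponification of a methyl ester by acyl–oxygen cleavage; acidification returns the free acid and the phenol.

Step 8
Reactants: 13 2-[3-(6-{2-[4-(2-hydroxyphenoxy)phenyl]ethyl}-2,3-dimethoxyphenoxy)phenyl]acetic acid
Product: 15 18-membered macrolactone (aryl ester between the ring D acetic acid chain and O1 of ring A; ring C 3,4-dimethoxy), via mixed anhydride 14 (not isolated)
Conditions: MNBA (2-methyl-6-nitrobenzoic anhydride, 1.3 equiv), DMAP (3 equiv), CH2Cl2, rt, 13 added over 12 h to a final 2 mM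
Reagents that add atoms: none
Why: Shiina macrolactonisation: the carboxylate forms mixed anhydride 14, DMAP takes over the arylacetyl group, and the ring A hydroxyl closes the ring under pseudo-high dilution. Phenols are readily acylated by acylpyridinium species, and the four rigid arenes keep the entropic cost of an 18-membered closure moderate.

Step 9
Reactants: 15 18-membered macrolactone
Product: 16 18-membered macrocyclic ketone (4-hydroxydeoxybenzoin: C=O on C4 of ring A, CH2 on ring D, OH free on C1 of ring A; ring C 3,4-dimethoxy)
Conditions: AlCl3 (5 equiv), PhNO2, 2 mM, 0 °C to rt; then ice-cold 1 M HCl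
Reagents that add atoms: none
Why: Proposed new method: AlCl3 binds the ester carbonyl, the acyl–oxygen bond ionises, and the arylacetyl cation that is set free remains tied through rings D, C and B to the aluminium phenoxide of ring A formed in the same event. Attack of the cation on C4 of ring A and loss of the proton give 16 as its aluminium phenoxide, which the acidic work-up protonates. The closest known reaction type is the Lewis-acid para-Fries rearrangement of open-chain aryl arylacetates to 4-hydroxydeoxybenzoins; what is new is that the shift must run across a macrolactone and so turn it into a carbocycle. The 18-membered carbocycle closes by electrophilic aromatic substitution (C-acylation of ring A by the tethered cation) as the 18-membered lactone opens, so the ring size is conserved and no stereocentre is formed. The step needs ring A to be acylated and not ring B or ring C: intramolecular attack on those rings would give strained 9- to 13-membered cyclophanes, ionisation turns the ring A oxygen into an anionic aluminate donor while AlCl3 ties up the vicinal methoxy oxygens of ring C, and the 2 mM concentration holds back acylation of a second molecule. Within ring A it needs C4: the phenoxide oxygen on C1 is a much stronger para director than the diaryl ether oxygen on C6, which rules against C3, and attack at C2 would place the aluminium-bearing oxygen inside the macrocycle and is the mode that low temperature and a polar solvent disfavour.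

Step 10
Reactants: 16 18-membered macrocyclic ketone
Product: 17 marchantin H ring C dimethyl ether (ring A hydroxyl free)
Conditions: Et3SiH (5 equiv), CF3CO2H, rt
Reagents that add atoms: none
Why: Ionic hydrogenation: the protonated ketone takes a hydride from the silane, the resulting carbinol ionises to a benzylic cation stabilised by the para hydroxyl, and a second hydride gives CH2. Aryl ethers and the phenol are untouched.

Step 11
Reactants: 17 marchantin H ring C dimethyl ether
Product: 18 marchantin H
Conditions: BBr3 (6 equiv), CH2Cl2, −78 °C to rt; then H2O
Reagents that add atoms: none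
Why: Boron tribromide ether cleavage: coordination to the methoxy oxygens and attack of bromide on the methyl carbons. The diaryl ethers have no alkyl carbon and survive, and water hydrolyses the aryl borates to the free triol.

## Compound list

1 | 2-(benzyloxy)phenol | Oc1ccccc1OCc1ccccc1 | starting material
2 | 4-fluorobenzaldehyde | O=Cc1ccc(F)cc1 | starting material
3 | 4-[2-(benzyloxy)phenoxy]benzaldehyde | O=Cc1ccc(Oc2ccccc2OCc2ccccc2)cc1 | intermediate
4 | {4-[2-(benzyloxy)phenoxy]phenyl}methanol | OCc1ccc(Oc2ccccc2OCc2ccccc2)cc1 | intermediate
5 | {4-[2-(benzyloxy)phenoxy]benzyl}triphenylphosphonium bromide | [Br-].C(c1ccc(Oc2ccccc2OCc2ccccc2)cc1)[P+](c1ccccc1)(c1ccccc1)c1ccccc1 | intermediate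
6 | 2-bromo-3,4-dimethoxybenzaldehyde | COc1ccc(C=O)c(Br)c1OC | starting material
7 | methyl 2-(3-hydroxyphenyl)acetate | COC(=O)Cc1cccc(O)c1 | starting material
8 | methyl 2-[3-(6-formyl-2,3-dimethoxyphenoxy)phenyl]acetate | COC(=O)Cc1cccc(Oc2c(C=O)ccc(OC)c2OC)c1 | intermediate
9 | {4-[2-(benzyloxy)phenoxy]benzylidene}triphenylphosphorane (ylide) | c1ccc(cc1)P(=Cc1ccc(Oc2ccccc2OCc2ccccc2)cc1)(c1ccccc1)c1ccccc1 | intermediate
10 | methyl 2-{3-[6-(2-{4-[2-(benzyloxy)phenoxy]phenyl}ethenyl)-2,3-dimethoxyphenoxy]phenyl}acetate (E/Z mixture) | COC(=O)Cc1cccc(Oc2c(C=Cc3ccc(Oc4ccccc4OCc4ccccc4)cc3)ccc(OC)c2OC)c1 | intermediate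
11 | methyl 2-{3-[6-(2-{4-[2-(benzyloxy)phenoxy]phenyl}ethyl)-2,3-dimethoxyphenoxy]phenyl}acetate | COC(=O)Cc1cccc(Oc2c(CCc3ccc(Oc4ccccc4OCc4ccccc4)cc3)ccc(OC)c2OC)c1 | intermediate
12 | methyl 2-[3-(6-{2-[4-(2-hydroxyphenoxy)phenyl]ethyl}-2,3-dimethoxyphenoxy)phenyl]acetate | COC(=O)Cc1cccc(Oc2c(CCc3ccc(Oc4ccccc4O)cc3)ccc(OC)c2OC)c1 | intermediate
13 | 2-[3-(6-{2-[4-(2-hydroxyphenoxy)phenyl]ethyl}-2,3-dimethoxyphenoxy)phenyl]acetic acid | OC(=O)Cc1cccc(Oc2c(CCc3ccc(Oc4ccccc4O)cc3)ccc(OC)c2OC)c1 | intermediate
14 | 2-methyl-6-nitrobenzoic 2-[3-(6-{2-[4-(2-hydroxyphenoxy)phenyl]ethyl}-2,3-dimethoxyphenoxy)phenyl]acetic anhydride | Cc1cccc([N+](=O)[O-])c1C(=O)OC(=O)Cc1cccc(Oc2c(CCc3ccc(Oc4ccccc4O)cc3)ccc(OC)c2OC)c1 | intermediate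
15 | 18-membered macrolactone (ring D–CH2–C(=O)–O1 of ring A; ring C 3,4-dimethoxy) | O=C1Cc2cccc(c2)Oc2c(CCc3ccc(cc3)Oc3ccccc3O1)ccc(OC)c2OC | intermediate
16 | 18-membered macrocyclic ketone (ring D–CH2–C(=O)–C4 of ring A; ring A OH free; ring C 3,4-dimethoxy) | Oc1ccc2cc1Oc1ccc(cc1)CCc1ccc(OC)c(OC)c1Oc1cccc(c1)CC2=O | intermediate
17 | marchantin H ring C dimethyl ether | Oc1ccc2cc1Oc1ccc(cc1)CCc1ccc(OC)c(OC)c1Oc1cccc(c1)CC2 | intermediate
18 | marchantin H | Oc1ccc2cc1Oc1ccc(cc1)CCc1ccc(O)c(O)c1Oc1cccc(c1)CC2 | target

## Step count and least certain steps

Total step count: 11. Longest linear sequence: 10 steps (steps 1, 2, 3, 5, 6, 7, 8, 9, 10, 11); step 4 is the side branch.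

Step 9 (key step, proposed new method). A para-Fries shift is in essence a dissociation followed by recombination, so its success here depends wholly on the tether and on dilution. After ionisation the acyl cation may fail to return to C4 and instead acylate the electron-rich ring C of a second molecule, which leads to oligomerisation. It may also migrate to C2 under chelation control, and the Lewis acid may strip the flanked methyl ether on C3 of ring C; this last process would be harmless, since both methyl ethers fall in step 11. The fallback uses known chemistry, sets out from starting materials 2 and 6 and returns to the route at target 18. It closes the D–A bridge by a McMurry coupling, a macrocyclisation established for macrocyclic bis(bibenzyl) ethers, so that no electrophilic aromatic substitution is needed. Methyl 3-hydroxy-4-methoxybenzoate F1 is arylated with 2 (K2CO3, DMF, 120 °C) to methyl 3-(4-formylphenoxy)-4-methoxybenzoate F2, which is reduced (NaBH4) to benzylic alcohol F3 and converted (PPh3·HBr, MeCN) into phosphonium bromide F4. Methyl 3-hydroxybenzoate F5 and 6 give, under the conditions of step 4, methyl 3-(6-formyl-2,3-dimethoxyphenoxy)benzoate F6. Wittig reaction of F4 with F6 (K2CO3, 18-crown-6) gives stilbene diester F7, hydrogenation (H2, Pd/C) gives bibenzyl diester F8, LiAlH4 gives bibenzyl diol F9 and MnO2 gives bibenzyl dialdehyde F10. Slow addition of F10 to TiCl4/Zn (low-valent titanium made in the flask) in refluxing THF closes the 18-membered ring as macrocyclic stilbene F11. Hydrogenation then gives tri-O-methylmarchantin H F12, and BBr3 cleaves its three methyl ethers to 18.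

Step 8. Intermolecular esterification (cyclic dimer and oligomers) may outrun ring closure, and the base may convert the activated arylacetyl unit into a ketene that condenses with itself. The fallback leaves the lactone out: 13 is added slowly to CF3SO3H at room temperature, where a carboxylic acid acylates a phenol directly at the para carbon. This is the open-chain version of the ring closure; it sets out from 13 and returns to the route at 16.

Step 4. Copper insertion into a C–Br bond flanked by formyl and methoxy may be slow, so that protodebromination competes, and the base may induce condensation of the arylacetate CH2 with the aldehyde. The fallback is a metal-free nucleophilic aromatic substitution: 7 reacts with 2-fluoro-3,4-dimethoxybenzaldehyde F13 (K2CO3, N,N-dimethylacetamide, 120 °C), in which the fluoride ortho to the formyl group is displaced by addition–elimination. It sets out from 7 and returns at 8.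

Step 10. The para-hydroxybenzylic cation may be captured by an arene (ring C of a second molecule) in place of the silane, or the reduction may stall after elimination to the macrocyclic stilbene. The fallback avoids a free cation in strong acid: 16 is reduced with NaBH4 in MeOH to macrocyclic carbinol F14 (racemic), and the para-hydroxybenzylic C–O bond is then removed by hydrogenolysis (H2, Pd/C, AcOH). It sets out from 16 and returns at 17.

## Further compounds

F1 | step 9 | methyl 3-hydroxy-4-methoxybenzoate | COC(=O)c1ccc(OC)c(O)c1
F2 | step 9 | methyl 3-(4-formylphenoxy)-4-methoxybenzoate | COC(=O)c1ccc(OC)c(Oc2ccc(C=O)cc2)c1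
F3 | step 9 | methyl 3-[4-(hydroxymethyl)phenoxy]-4-methoxybenzoate (benzylic alcohol) | COC(=O)c1ccc(OC)c(Oc2ccc(CO)cc2)c1
F4 | step 9 | {4-[2-methoxy-5-(methoxycarbonyl)phenoxy]benzyl}triphenylphosphonium bromide | [Br-].COC(=O)c1ccc(OC)c(Oc2ccc(C[P+](c3ccccc3)(c3ccccc3)c3ccccc3)cc2)c1
F5 | step 9 | methyl 3-hydroxybenzoate | COC(=O)c1cccc(O)c1
F6 | step 9 | methyl 3-(6-formyl-2,3-dimethoxyphenoxy)benzoate | COC(=O)c1cccc(Oc2c(C=O)ccc(OC)c2OC)c1
F7 | step 9 | stilbene diester (E/Z mixture) | COC(=O)c1cccc(Oc2c(C=Cc3ccc(Oc4cc(C(=O)OC)ccc4OC)cc3)ccc(OC)c2OC)c1
F8 | step 9 | bibenzyl diester | COC(=O)c1cccc(Oc2c(CCc3ccc(Oc4cc(C(=O)OC)ccc4OC)cc3)ccc(OC)c2OC)c1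
F9 | step 9 | bibenzyl diol | OCc1cccc(Oc2c(CCc3ccc(Oc4cc(CO)ccc4OC)cc3)ccc(OC)c2OC)c1
F10 | step 9 | bibenzyl dialdehyde | O=Cc1cccc(Oc2c(CCc3ccc(Oc4cc(C=O)ccc4OC)cc3)ccc(OC)c2OC)c1
F11 | step 9 | macrocyclic stilbene (E/Z mixture) | COc1ccc2cc1Oc1ccc(cc1)CCc1ccc(OC)c(OC)c1Oc1cccc(c1)C=C2
F12 | step 9 | tri-O-methylmarchantin H | COc1ccc2cc1Oc1ccc(cc1)CCc1ccc(OC)c(OC)c1Oc1cccc(c1)CC2
F0 | step 8 | none | none
F13 | step 4 | 2-fluoro-3,4-dimethoxybenzaldehyde | COc1ccc(C=O)c(F)c1OC
F14 | step 10 | macrocyclic carbinol (racemic, one enantiomer drawn) | Oc1ccc2cc1Oc1ccc(cc1)CCc1ccc(OC)c(OC)c1Oc1cccc(c1)C[C@H]2O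
A1 | alternative 1 | macrocyclic 3-aryloxycyclohex-2-enone (racemic, one enantiomer drawn) | O=C1C=C2C[C@H](C1)CCc1ccc(OC)c(c1)Oc1ccc(cc1)CCc1ccc(OC)c(OC)c1O2
A2 | alternative 1 | open-chain chloroenone phenol (racemic, one enantiomer drawn) | O=C1C=C(Cl)C[C@H](C1)CCc1ccc(OC)c(c1)Oc1ccc(cc1)CCc1ccc(OC)c(OC)c1O
A3 | alternative 2 | bromo dichloro di-O-methyl macrocyclic diaryl ether | Oc1c(Br)cc2cc1Oc1c(Cl)cc(cc1Cl)CCc1ccc(OC)c(OC)c1Oc1cccc(c1)CC2
A4 | alternative 2 | open-chain bis(dihalophenol) | Oc1c(Br)cc(cc1Br)CCc1cccc(c1)Oc1c(CCc2cc(Cl)c(O)c(Cl)c2)ccc(OC)c1OC
A5 | alternative 3 | tri-O-methylmarchantin H | COc1ccc2cc1Oc1ccc(cc1)CCc1ccc(OC)c(OC)c1Oc1cccc(c1)CC2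
A6 | alternative 3 | 19-membered aryl benzoate macrolactone | COc1ccc2cc1OC(=O)c1ccc(cc1)CCc1ccc(OC)c(OC)c1Oc1cccc(c1)CC2
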